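**Retrosynthetic overview** (bornane numbering: C1 = methyl-bearing bridgehead, C2 = O–CH, C6 = CH carrying the benzylic carbon, C7 = CMe2)
1. End game: the formyl group comes last (Vilsmeier–Haack at the only free arene CH); before that the benzylic CH2 is uncovered from a temporary CH(OSiEt3) group and a born-5-ene is hydrogenated.
2. Key disconnection: C1–C2 and C3–C4 by an intramolecular Diels–Alder reaction of an aryl vinyl ether (C2=C3) with a 1,5,5-trimethylcyclopentadiene (C1, C6, C5, C4; C7 = CMe2). The six-membered carbocycle of the bicyclo[2.2.1] core and the seven-membered benzoxepine form together, after the two five-membered/aromatic rings that are bought.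
3. Enabling feature: O on C2 and the benzylic carbon on C6 are both endo on the two carbons flanking quaternary C1 and sit ortho on the arene. Benzylic C, two arene carbons and O therefore make a four-atom tether from diene C2 to the dienophile; quaternary C7 blocks 1,5-H shifts of the diene.
4. Absolute configuration: a temporary (R)-silyloxy stereocentre at the benzylic carbon, set by catalytic asymmetric Ni/Cr coupling, steers the cycloaddition through A(1,3) strain with the C1 methyl and is then removed.
5. Fragments: aryl aldehyde 10 from phlorisovalerophenone (three steps); dienyl triflate 5 from 4,4-dimethylcyclopentenone (two steps).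

Key step: step 8

Remark: phlorisovalerophenone (6) is taken as a catalogue compound (otherwise one Friedel–Crafts acylation of phloroglucinol with isovaleryl chloride).

Step 1
Reactants: 1 4,4-dimethylcyclopent-2-en-1-one
Product: 3 4,4,5-trimethylcyclopent-2-en-1-one (racemic), via lithium enolate 2 (not isolated)
Conditions: LDA, THF, −78 °C; MeI, DMPU, −78 → −20 °C
Reagents that add atoms: iodomethane, CI
Why: Kinetic α′-deprotonation (C5 is the only enolisable carbon) and enolate C-methylation; the new stereocentre is racemic and is erased in step 2.

Step 2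
Reactants: 3 4,4,5-trimethylcyclopent-2-en-1-one
Product: 5 1,5,5-trimethylcyclopenta-1,3-dien-2-yl trifluoromethanesulfonate, via lithium trimethyldienolate 4 (not isolated)
Conditions: LDA, THF, −78 °C; PhNTf2, −78 °C → rt
Reagents that add atoms: N-phenylbis(trifluoromethanesulfonimide), O=S(=O)(N(c1ccccc1)S(=O)(=O)C(F)(F)F)C(F)(F)F
Why: Enol triflate formation by O-sulfonylation of the cross-conjugated dienolate, which can form only towards C5 and gives the 5,5-dimethyl-blocked cyclopentadiene as a single isomer.

Step 3
Reactants: 6 phlorisovalerophenone (3-methyl-1-(2,4,6-trihydroxyphenyl)butan-1-one)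
Product: 7 1-[4-(2-chloroethoxy)-2,6-dihydroxyphenyl]-3-methylbutan-1-one
Conditions: BrCH2CH2Cl (1.1 equiv), K2CO3 (1.05 equiv), DMF, 40 °C
Reagents that add atoms: 1-bromo-2-chloroethane, ClCCBr
Why: Williamson etherification at the 4-OH, which is para to the acyl group, not chelated and the most acidic, with bromide displaced in preference to chloride; the chloroethyl group is a masked vinyl ether.

Step 4
Reactants: 7 1-[4-(2-chloroethoxy)-2,6-dihydroxyphenyl]-3-methylbutan-1-one
Product: 9 6-(2-chloroethoxy)-2,4-dihydroxy-3-(3-methylbutanoyl)benzaldehyde, via iminium chloride 8 (not isolated)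
Conditions: POCl3, DMF, EtOAc, 0 °C → rt; then H2O, NaOAc, 50 °C
Reagents that add atoms: N,N-dimethylformamide, CN(C)C=O; water, O
Why: Vilsmeier–Haack formylation; the two free ring positions are equivalent by symmetry and the first formyl group deactivates the ring against a second.

Step 5
Reactants: 9 6-(2-chloroethoxy)-2,4-dihydroxy-3-(3-methylbutanoyl)benzaldehyde
Product: 10 2,4-bis(benzyloxy)-6-(2-chloroethoxy)-3-(3-methylbutanoyl)benzaldehyde
Conditions: BnBr (2.5 equiv), K2CO3, DMF, 60 °C
Reagents that add atoms: benzyl bromide, BrCc1ccccc1
Why: Exhaustive Williamson benzylation of both chelated phenols, which caps the oxygen ortho to the future benzylic centre (no o-quinone methide chemistry) with groups that step 9 removes.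

Step 6
Reactants: 10 2,4-bis(benzyloxy)-6-(2-chloroethoxy)-3-(3-methylbutanoyl)benzaldehyde; 5 1,5,5-trimethylcyclopenta-1,3-dien-2-yl trifluoromethanesulfonate
Product: 11 1-[2,6-bis(benzyloxy)-4-(2-chloroethoxy)-3-{(R)-(triethylsilyloxy)(1,5,5-trimethylcyclopenta-1,3-dien-2-yl)methyl}phenyl]-3-methylbutan-1-one
Conditions: CrCl2 (10 mol%), chiral oxazoline–sulfonamide ligand (11 mol%), proton sponge, NiCl2·DMP (2 mol%), Mn, LiCl, TESCl, MeCN, rt
Reagents that add atoms: chlorotriethylsilane, CC[Si](Cl)(CC)CC
Why: Catalytic asymmetric Nozaki–Hiyama–Kishi alkenylation, in which Ni(0) inserts into the dienyl C–OTf bond and the ligand-bound Cr(III) alkenyl adds to the aldehyde only (aryl ketone and alkyl chloride are inert); the ligand antipode is chosen to give the (R)-carbinol (CIP order O > aryl > dienyl > H), released by TESCl directly as its silyl ether so that the acid-labile free alcohol is never handled.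

Step 7
Reactants: 11 (R)-silyl ether with 2-chloroethoxy group
Product: 12 1-[2,6-bis(benzyloxy)-4-(ethenyloxy)-3-{(R)-(triethylsilyloxy)(1,5,5-trimethylcyclopenta-1,3-dien-2-yl)methyl}phenyl]-3-methylbutan-1-one
Conditions: t-BuOK (2.5 equiv), THF, 0 °C
Reagents that add atoms: none
Why: E2 dehydrochlorination of the aryl 2-chloroethyl ether to the aryl vinyl ether; the ketone is only reversibly enolised and the benzylic C–H should be too weakly acidic under these conditions for the stereocentre to be touched.

Step 8
Reactants: 12 aryl vinyl ether with tethered trimethylcyclopentadiene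
Product: 13 Diels–Alder adduct: born-5-ene bridged by a benzoxepine (C2–O–aryl endo, C6–CH(OSiEt3)–aryl), two OBn and isovaleryl on the arene; C1, C2 and C4 arranged as in 17, benzylic carbon R
Conditions: PhMe (5 mM), BHT, 2,6-di-tert-butyl-4-methylpyridine (cat.), sealed tube, 190 °C
Reagents that add atoms: none
Why: A thermal, concerted but asynchronous [4π+2π] cycloaddition joins the vinyl ether CH (C2) to the methyl-bearing diene terminus (C1) and its CH2 (C3) to the other terminus (C4); the closest known reaction type is the intramolecular Diels–Alder reaction of alkyl cyclopentadienes with unactivated tethered alkenes. The six-membered carbocycle of the bicyclo[2.2.1]heptene closes by the [4+2] mode and the seven-membered oxepine closes as the tether ring when C1–C2 forms. Relative configuration at C1, C2 and C4 follows from suprafacial addition and from the four-atom tether, which can only reach C2 with its oxygen endo; in this early transition state the benzylic carbon (in the diene plane) and the endo oxygen lie about as far apart as two ortho substituents, so the tether fits with little strain. Absolute configuration is relayed from the (R)-benzylic centre: the aryl group must sit on the dienophile face, and A(1,3) strain with the C1 methyl then places H, not OSiEt3, next to that methyl, so one diene face is selected. Regiochemistry is secured because the reverse orientation would put a bridgehead alkene in an eight-membered ring. Quaternary C7 rules out 1,5-H shifts and slows dimerisation, and the para-acyl group makes the vinyl ether a near-neutral dienophile.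

Step 9
Reactants: 13 Diels–Alder adduct
Product: 14 saturated diphenol: bornane with endo C2–O–aryl and endo C6–CH(OSiEt3)–aryl (benzylic carbon R), both phenols free
Conditions: H2 (4 atm), Pd/C, EtOAc, rt
Reagents that add atoms: none
Why: Heterogeneous hydrogenation of the strained C5=C6 bond, which can take H2 only on its exo face because the endo face is covered by the benzoxepine and only the cis (endo) ring fusion is geometrically possible, which sets C6; both benzyl ethers are hydrogenolysed and the silyl ether should survive in neutral aprotic medium (any early C–O hydrogenolysis only anticipates step 10).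

Step 10
Reactants: 14 saturated diphenol silyl ether
Product: 15 des-formyl target, (1R,2S,4R,6S) in bornane numbering
Conditions: Et3SiH (5 equiv), TFA (10 equiv), CH2Cl2, −20 → 0 °C
Reagents that add atoms: none
Why: Ionic hydrogenation, in which acid ionises the benzylic silyl ether to the 2,4,6-trioxygenated benzylic cation (o-quinone methide) that takes hydride from Et3SiH much faster than the chelated aryl ketone is reduced, erasing the temporary stereocentre.

Step 11
Reactants: 15 des-formyl target
Product: 17 CNP0246493.1, via iminium chloride 16 (not isolated)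
Conditions: POCl3, DMF, MeCN, 0 °C → rt; then H2O, NaOAc, 50 °C
Reagents that add atoms: N,N-dimethylformamide, CN(C)C=O; water, O
Why: Vilsmeier–Haack formylation at the only unsubstituted aromatic carbon, activated by an ortho OH, an ortho O-alkyl and a para OH, under conditions mild enough for the secondary bornyl aryl ether.

**Compound list**
1 | 4,4-dimethylcyclopent-2-en-1-one | O=C1C=CC(C)(C)C1 | starting material
2 | lithium 3,3-dimethylcyclopenta-1,4-dien-1-olate | [Li+].[O-]C1=CC(C)(C)C=C1 | intermediate
3 | 4,4,5-trimethylcyclopent-2-en-1-one (racemic) | CC1C(=O)C=CC1(C)C | intermediate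
4 | lithium 2,3,3-trimethylcyclopenta-1,4-dien-1-olate | [Li+].[O-]C1=C(C)C(C)(C)C=C1 | intermediate
5 | 1,5,5-trimethylcyclopenta-1,3-dien-2-yl trifluoromethanesulfonate | CC1=C(OS(=O)(=O)C(F)(F)F)C=CC1(C)C | intermediate
6 | phlorisovalerophenone | CC(C)CC(=O)c1c(O)cc(O)cc1O | starting material
7 | 1-[4-(2-chloroethoxy)-2,6-dihydroxyphenyl]-3-methylbutan-1-one | CC(C)CC(=O)c1c(O)cc(OCCCl)cc1O | intermediate
8 | Vilsmeier iminium chloride of 9 | CC(C)CC(=O)c1c(O)cc(OCCCl)c(C=[N+](C)C)c1O.[Cl-] | intermediate
9 | 6-(2-chloroethoxy)-2,4-dihydroxy-3-(3-methylbutanoyl)benzaldehyde | CC(C)CC(=O)c1c(O)cc(OCCCl)c(C=O)c1O | intermediate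
10 | 2,4-bis(benzyloxy)-6-(2-chloroethoxy)-3-(3-methylbutanoyl)benzaldehyde | CC(C)CC(=O)c1c(OCc2ccccc2)cc(OCCCl)c(C=O)c1OCc3ccccc3 | intermediate
11 | (R)-benzylic triethylsilyl ether, 2-chloroethyl aryl ether | CC(C)CC(=O)c1c(OCc2ccccc2)cc(OCCCl)c(c1OCc3ccccc3)[C@H](O[Si](CC)(CC)CC)C4=C(C)C(C)(C)C=C4 | intermediate
12 | (R)-benzylic triethylsilyl ether, aryl vinyl ether | CC(C)CC(=O)c1c(OCc2ccccc2)cc(OC=C)c(c1OCc3ccccc3)[C@H](O[Si](CC)(CC)CC)C4=C(C)C(C)(C)C=C4 | intermediate
13 | Diels–Alder adduct (born-5-ene bridged by benzoxepine, bis-benzyl ether, benzylic (R)-OSiEt3) | CC(C)CC(=O)c1c(OCc4ccccc4)cc2c(c1OCc5ccccc5)[C@H](O[Si](CC)(CC)CC)C1=C[C@@H]3C[C@H](O2)[C@@]1(C)C3(C)C | intermediate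
14 | saturated diphenol with benzylic (R)-OSiEt3 | CC(C)CC(=O)c1c(O)cc2c(c1O)[C@H](O[Si](CC)(CC)CC)[C@@H]1C[C@@H]3C[C@H](O2)[C@@]1(C)C3(C)C | intermediate
15 | des-formyl target | CC(C)CC(=O)c1c(O)cc2c(c1O)C[C@@H]1C[C@@H]3C[C@H](O2)[C@@]1(C)C3(C)C | intermediate
16 | Vilsmeier iminium chloride of 17 | CC(C)CC(=O)c1c(O)c(C=[N+](C)C)c2c(c1O)C[C@@H]1C[C@@H]3C[C@H](O2)[C@@]1(C)C3(C)C.[Cl-] | intermediate
17 | CNP0246493.1, (1R,2S,4R,6S) in bornane numbering | CC(C)CC(=O)c1c(O)c(C=O)c2c(c1O)C[C@@H]1C[C@@H]3C[C@H](O2)[C@@]1(C)C3(C)C | target

**Total steps:** 11. **Longest linear sequence:** 9 (steps 3–11 from 6).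

**Steps most likely to fail**

Step 8. Bond formation at the methyl-bearing diene terminus next to the quaternary carbon may be slow, so that at 190 °C ionisation or elimination of the dienylic silyl ether, or loss of facial selectivity, competes. The fallback changes the bond-forming mechanism from a neutral concerted to an open-shell stepwise cycloaddition: a hole-catalysed (radical-cation) Diels–Alder reaction at ambient temperature (Ru(bpz)3(PF6)2 1 mol%, visible light, air, MeNO2). One-electron oxidation of the electron-rich diene, stepwise [4+2] with the vinyl ether under the same tether and A(1,3) constraints, and back electron transfer would take 12 directly to 13; no new compound (F0).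

Step 6. Face discrimination at the di-ortho-substituted aldehyde may be poor, giving low enantiomeric purity. The fallback replaces asymmetric induction by resolution. It sets out from 10 and 5: the same Ni/Cr coupling without the chiral ligand (Mn, TESCl) gives the racemic silyl ether F1, which is separated on a chiral stationary phase (preparative SFC); the (R)-enantiomer is 11, where the route is rejoined.

Step 9. Saturation of the shielded trisubstituted C5=C6 bond may stall, or allylic C–O hydrogenolysis with double-bond migration may run ahead of it. The fallback sets out from 13 and separates the two events. A metal-hydride hydrogen-atom-transfer hydrogenation (Mn(dpm)3 cat., PhSiH3, t-BuOOH, i-PrOH, rt) forms the tertiary C6 radical, which can only be quenched on the exo face, giving the saturated bis(benzyl ether) F2. Hydrogenolysis of the benzyl ethers (H2, Pd(OH)2/C, EtOAc) then returns to 14.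

**Further compounds**
F0 | step 8 | none | none
F1 | step 6 | racemic benzylic triethylsilyl ether (racemate of 11) | CC(C)CC(=O)c1c(OCc2ccccc2)cc(OCCCl)c(c1OCc3ccccc3)C(O[Si](CC)(CC)CC)C4=C(C)C(C)(C)C=C4
F2 | step 9 | saturated bis(benzyl ether) with benzylic (R)-OSiEt3 | CC(C)CC(=O)c1c(OCc4ccccc4)cc2c(c1OCc5ccccc5)[C@H](O[Si](CC)(CC)CC)[C@@H]1C[C@@H]3C[C@H](O2)[C@@]1(C)C3(C)C
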